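**Retrosynthetic overview**
- The route rests on the chroman benzene ring (C4a'–C5'–C6'–C7'–C8'–C8a'): its oxygens at C5' and C8a' are meta and flank the alkyl-bearing C4a', and C6' next to C5' carries coumarin C3. This is the pattern a vinylketene/siloxyalkyne benzannulation assembles.
- Target ⇒ debenzylation, acid closure of the pyran (O1'–C2'), desilylation and C5' O-methylation ⇒ resorcinol monosilyl ether ⇒ photo-Wolff benzannulation (C7'–C8', C5'–C4a', C8a'–C8', C5'–C6') of a coumarinyl diazo enone with a siloxyalkyne.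
- Diazo enone ⇒ coumarin-3-acrylic acid ⇒ Knoevenagel/lactonization of a 4-O-benzyl salicylaldehyde with diethyl glutaconate. Siloxyalkyne ⇒ silyl-protected 2-methylhex-5-yn-2-ol by acetylide oxygenation and O-silylation.
- Ring order: coumarin pyranone ring, then the chroman benzene ring (key step), then the dihydropyran ring.

Key step: step 8

Assumption: primed locants refer to the chroman unit and unprimed ones to the coumarin; the target is achiral; 2,4-dihydroxy-6-methoxybenzaldehyde and diethyl glutaconate (an E/Z mixture that equilibrates under amine catalysis) are taken as catalogue compounds.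

**Route**

Step 1
Reactants: 1 ethyl pent-4-ynoate
Product: 2 2-methylhex-5-yn-2-ol
Conditions: MeMgBr (3 equiv), THF, 0 °C; aq. NH4Cl
Reagents that add atoms: methylmagnesium bromide, C[Mg]Br
Why: Double Grignard addition to the ester should give the tertiary carbinol, with the terminal alkyne recovered unchanged after work-up.

Step 2
Reactants: 2 2-methylhex-5-yn-2-ol
Product: 3 triethyl[(2-methylhex-5-yn-2-yl)oxy]silane
Conditions: Et3SiOTf, 2,6-lutidine, CH2Cl2, −78 → 0 °C
Reagents that add atoms: triethylsilyl trifluoromethanesulfonate, CC[Si](CC)(CC)OS(=O)(=O)C(F)(F)F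
Why: Silyl triflate/lutidine silylation is the standard way to cap a hindered tertiary alcohol and leaves the alkyne C–H untouched.

Step 3
Reactants: 3 triethyl[(2-methylhex-5-yn-2-yl)oxy]silane
Product: 6 triethyl{[2-methyl-6-(triisopropylsilyloxy)hex-5-yn-2-yl]oxy}silane, via lithium acetylide 4 (not isolated), via lithium ynolate 5 (not isolated)
Conditions: n-BuLi, THF, −78 °C; t-BuOOLi (t-BuOOH + LiN(SiMe3)2), −78 → 0 °C; i-Pr3SiOTf, −78 → 0 °C
Reagents that add atoms: tert-butyl hydroperoxide, CC(C)(C)OO; triisopropylsilyl trifluoromethanesulfonate, CC(C)[Si](OS(=O)(=O)C(F)(F)F)(C(C)C)C(C)C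
Why: Acetylide oxygenation (attack of the acetylide on the electrophilic oxygen of lithium tert-butyl peroxide) should give the ynolate, which the bulky silyl triflate traps on oxygen, not carbon, to give the siloxyalkyne.

Step 4
Reactants: 7 2,4-dihydroxy-6-methoxybenzaldehyde
Product: 8 4-(benzyloxy)-2-hydroxy-6-methoxybenzaldehyde
Conditions: BnBr (1.05 equiv), NaHCO3, MeCN, 70 °C
Reagents that add atoms: benzyl bromide, BrCc1ccccc1
Why: Williamson etherification with a weak base should alkylate only the C4 hydroxyl, because the C2 hydroxyl is hydrogen-bonded to the aldehyde and far less nucleophilic.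

Step 5
Reactants: 8 4-(benzyloxy)-2-hydroxy-6-methoxybenzaldehyde; 9 diethyl (2E)-pent-2-enedioate (diethyl glutaconate)
Product: 10 ethyl (2E)-3-[7-(benzyloxy)-5-methoxy-2-oxo-2H-chromen-3-yl]prop-2-enoate
Conditions: piperidine (cat.), AcOH (cat.), EtOH, reflux
Reagents that add atoms: none
Why: Knoevenagel condensation at the doubly activated methylene of the glutaconate, then lactonization of the ortho phenol onto the cis ester, should close the coumarin pyranone ring and leave the (E)-acrylate at C3.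

Step 6
Reactants: 10 ethyl (2E)-3-[7-(benzyloxy)-5-methoxy-2-oxo-2H-chromen-3-yl]prop-2-enoate
Product: 12 (2E)-3-[7-(benzyloxy)-5-methoxy-2-oxo-2H-chromen-3-yl]prop-2-enoic acid, via trilithium coumarinate 11 (not isolated)
Conditions: LiOH·H2O (4 equiv), THF–H2O, 20 °C; then 1 M HCl, pH 2
Reagents that add atoms: lithium hydroxide, [Li+].[OH-]
Why: Saponification cleaves the ethyl ester while the lactone opens to the (Z)-coumarinate, whose fixed alkene geometry should make relactonization spontaneous on acidification.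

Step 7
Reactants: 12 (2E)-3-[7-(benzyloxy)-5-methoxy-2-oxo-2H-chromen-3-yl]prop-2-enoic acid
Product: 14 7-(benzyloxy)-3-[(1E)-4-diazo-3-oxobut-1-en-1-yl]-5-methoxy-2H-chromen-2-one, via acid chloride 13 (not isolated)
Conditions: (COCl)2, DMF (cat.), CH2Cl2, 0 → 20 °C; evaporate; CH2N2 (3 equiv), Et2O–THF, 0 °C
Reagents that add atoms: oxalyl chloride, O=C(Cl)C(=O)Cl (chlorine of 13 only); diazomethane, C=[N+]=[N-]
Why: C-Acylation of diazomethane by the acid chloride (the diazo ketone stage of the Arndt–Eistert sequence) should outrun dipolar cycloaddition to the β-aryl-type alkene, with a second equivalent of diazomethane scavenging HCl.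

Step 8
Reactants: 14 7-(benzyloxy)-3-[(1E)-4-diazo-3-oxobut-1-en-1-yl]-5-methoxy-2H-chromen-2-one; 6 triethyl{[2-methyl-6-(triisopropylsilyloxy)hex-5-yn-2-yl]oxy}silane
Product: 19 7-(benzyloxy)-3-{2-hydroxy-3-[3-methyl-3-(triethylsilyloxy)butyl]-4-(triisopropylsilyloxy)phenyl}-5-methoxy-2H-chromen-2-one, via vinylketene 15 (not isolated), via vinylcyclobutenone 16 (not isolated), via dienylketene 17 (not isolated), via cyclohexadienone 18 (not isolated)
Conditions: hν (405 nm LEDs), 6 (1.5 equiv), degassed ClCH2CH2Cl (0.02 M), 20 °C; then 80 °C, dark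
Reagents that add atoms: none
Why: Excitation of the diazo enone expels N2 and the alkenyl group migrates to the carbene carbon (Wolff rearrangement, forming C7'–C8') to give vinylketene 15, the siloxyalkyne adds to the ketene C=C in a [2+2] cycloaddition (C5'–C4a' and C8a'–C8'), and on warming cyclobutenone 16 opens reversibly (4π) to dienylketene 17. The chroman benzene ring is closed by a thermal disrotatory 6π electrocyclization that joins the ketene carbon C5' to the alkene terminus C6', and enolization of dienone 18 delivers the phenol. This is the diazo ketone variant of the Danheiser benzannulation, a known reaction of β-aryl diazo enones with triisopropylsiloxyalkynes. No stereocentre is created, since the only sp3 ring carbon of 18 is lost on aromatization, and light-induced E/Z scrambling of the enone is harmless because both alkene isomers converge on 18. The selectivity needed is the orientation of the [2+2]: the ynol ether is polarized so that its alkyl-bearing carbon is the nucleophile and bonds to the ketene carbonyl carbon, which places the side chain between the free C5' hydroxyl and the C8a' silyl ether. Violet light should be absorbed by the extended coumarin–enone–diazo chromophore but not by the 3-arylcoumarin product or the alkyne, and high dilution should suppress coumarin [2+2] photodimerization.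

Step 9
Reactants: 19 7-(benzyloxy)-3-{2-hydroxy-3-[3-methyl-3-(triethylsilyloxy)butyl]-4-(triisopropylsilyloxy)phenyl}-5-methoxy-2H-chromen-2-one
Product: 20 7-(benzyloxy)-5-methoxy-3-{2-methoxy-3-[3-methyl-3-(triethylsilyloxy)butyl]-4-(triisopropylsilyloxy)phenyl}-2H-chromen-2-one
Conditions: MeI, K2CO3, acetone, 50 °C
Reagents that add atoms: iodomethane, CI
Why: Williamson methylation of the only free hydroxyl (the C5' phenol derived from the ketene carbonyl) should fix the C5' methoxy group, while the aryl silyl ether and the lactone tolerate anhydrous carbonate.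

Step 10
Reactants: 20 7-(benzyloxy)-5-methoxy-3-{2-methoxy-3-[3-methyl-3-(triethylsilyloxy)butyl]-4-(triisopropylsilyloxy)phenyl}-2H-chromen-2-one
Product: 21 7-(benzyloxy)-3-[4-hydroxy-3-(3-hydroxy-3-methylbutyl)-2-methoxyphenyl]-5-methoxy-2H-chromen-2-one
Conditions: Bu4NF (3 equiv), THF, 0 → 20 °C
Reagents that add atoms: none
Why: Fluoride-mediated desilylation should remove the aryl triisopropylsilyl ether and the tertiary triethylsilyl ether in one operation, exposing the C8a' phenol and the tertiary carbinol.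

Step 11
Reactants: 21 7-(benzyloxy)-3-[4-hydroxy-3-(3-hydroxy-3-methylbutyl)-2-methoxyphenyl]-5-methoxy-2H-chromen-2-one
Product: 22 7-(benzyloxy)-5-methoxy-3-(5-methoxy-2,2-dimethyl-3,4-dihydro-2H-chromen-6-yl)-2H-chromen-2-one
Conditions: TsOH·H2O (10 mol %), toluene, 70 °C
Reagents that add atoms: none
Why: In this acid-catalysed cyclodehydration the tertiary carbinol ionizes and the only free phenol oxygen, at C8a', should capture the cation in a six-membered closure (O1'–C2') to give the 2,2-dimethylchroman, C5' being unable to compete because it is already methylated.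

Step 12
Reactants: 22 7-(benzyloxy)-5-methoxy-3-(5-methoxy-2,2-dimethyl-3,4-dihydro-2H-chromen-6-yl)-2H-chromen-2-one
Product: 23 7-hydroxy-5-methoxy-3-(5-methoxy-2,2-dimethyl-3,4-dihydro-2H-chromen-6-yl)-2H-chromen-2-one
Conditions: H2 (1 atm), 10% Pd/C, EtOAc–MeOH, 20 °C
Reagents that add atoms: none
Why: Catalytic hydrogenolysis should cleave the benzyl ether well before the hindered, aryl-conjugated coumarin C3=C4 bond is reduced, provided the reaction is stopped after one equivalent of hydrogen.

**Compound list**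

1 | ethyl pent-4-ynoate | CCOC(=O)CCC#C | starting material
2 | 2-methylhex-5-yn-2-ol | CC(C)(O)CCC#C | intermediate
3 | triethyl[(2-methylhex-5-yn-2-yl)oxy]silane | CC[Si](CC)(CC)OC(C)(C)CCC#C | intermediate
4 | lithium 5-methyl-5-(triethylsilyloxy)hex-1-yn-1-ide | [Li+].[C-]#CCCC(C)(C)O[Si](CC)(CC)CC | intermediate
5 | lithium 5-methyl-5-(triethylsilyloxy)hex-1-yn-1-olate | [Li+].[O-]C#CCCC(C)(C)O[Si](CC)(CC)CC | intermediate
6 | triethyl{[2-methyl-6-(triisopropylsilyloxy)hex-5-yn-2-yl]oxy}silane | CC[Si](CC)(CC)OC(C)(C)CCC#CO[Si](C(C)C)(C(C)C)C(C)C | intermediate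
7 | 2,4-dihydroxy-6-methoxybenzaldehyde | COc1cc(O)cc(O)c1C=O | starting material
8 | 4-(benzyloxy)-2-hydroxy-6-methoxybenzaldehyde | COc1cc(OCc2ccccc2)cc(O)c1C=O | intermediate
9 | diethyl (2E)-pent-2-enedioate | CCOC(=O)C/C=C/C(=O)OCC | starting material
10 | ethyl (2E)-3-[7-(benzyloxy)-5-methoxy-2-oxo-2H-chromen-3-yl]prop-2-enoate | CCOC(=O)/C=C/c1cc2c(OC)cc(OCc3ccccc3)cc2oc1=O | intermediate
11 | trilithium (2E,4Z)-4-{[4-(benzyloxy)-2-methoxy-6-oxidophenyl]methylidene}pent-2-enedioate | [Li+].[Li+].[Li+].[O-]C(=O)/C=C/C(=C/c1c([O-])cc(OCc2ccccc2)cc1OC)C(=O)[O-] | intermediate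
12 | (2E)-3-[7-(benzyloxy)-5-methoxy-2-oxo-2H-chromen-3-yl]prop-2-enoic acid | OC(=O)/C=C/c1cc2c(OC)cc(OCc3ccccc3)cc2oc1=O | intermediate
13 | (2E)-3-[7-(benzyloxy)-5-methoxy-2-oxo-2H-chromen-3-yl]prop-2-enoyl chloride | ClC(=O)/C=C/c1cc2c(OC)cc(OCc3ccccc3)cc2oc1=O | intermediate
14 | 7-(benzyloxy)-3-[(1E)-4-diazo-3-oxobut-1-en-1-yl]-5-methoxy-2H-chromen-2-one | [N-]=[N+]=CC(=O)/C=C/c1cc2c(OC)cc(OCc3ccccc3)cc2oc1=O | intermediate
15 | 7-(benzyloxy)-5-methoxy-3-[(1E)-4-oxobuta-1,3-dien-1-yl]-2H-chromen-2-one | O=C=C/C=C/c1cc2c(OC)cc(OCc3ccccc3)cc2oc1=O | intermediate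
16 | 7-(benzyloxy)-5-methoxy-3-[(E)-2-{3-[3-methyl-3-(triethylsilyloxy)butyl]-4-oxo-2-(triisopropylsilyloxy)cyclobut-2-en-1-yl}ethenyl]-2H-chromen-2-one (racemic) | O=C1C(CCC(C)(C)O[Si](CC)(CC)CC)=C(O[Si](C(C)C)(C(C)C)C(C)C)C1/C=C/c1cc2c(OC)cc(OCc3ccccc3)cc2oc1=O | intermediate
17 | 7-(benzyloxy)-5-methoxy-3-[(1E,3E)-5-[3-methyl-3-(triethylsilyloxy)butyl]-6-oxo-4-(triisopropylsilyloxy)hexa-1,3,5-trien-1-yl]-2H-chromen-2-one | O=C=C(CCC(C)(C)O[Si](CC)(CC)CC)/C(O[Si](C(C)C)(C(C)C)C(C)C)=C\C=C\c1cc2c(OC)cc(OCc3ccccc3)cc2oc1=O | intermediate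
18 | 7-(benzyloxy)-5-methoxy-3-{3-[3-methyl-3-(triethylsilyloxy)butyl]-2-oxo-4-(triisopropylsilyloxy)cyclohexa-3,5-dien-1-yl}-2H-chromen-2-one (racemic) | O=C1C(CCC(C)(C)O[Si](CC)(CC)CC)=C(O[Si](C(C)C)(C(C)C)C(C)C)C=CC1c1cc2c(OC)cc(OCc3ccccc3)cc2oc1=O | intermediate
19 | 7-(benzyloxy)-3-{2-hydroxy-3-[3-methyl-3-(triethylsilyloxy)butyl]-4-(triisopropylsilyloxy)phenyl}-5-methoxy-2H-chromen-2-one | Oc1c(CCC(C)(C)O[Si](CC)(CC)CC)c(O[Si](C(C)C)(C(C)C)C(C)C)ccc1-c1cc2c(OC)cc(OCc3ccccc3)cc2oc1=O | intermediate
20 | 7-(benzyloxy)-5-methoxy-3-{2-methoxy-3-[3-methyl-3-(triethylsilyloxy)butyl]-4-(triisopropylsilyloxy)phenyl}-2H-chromen-2-one | COc1c(CCC(C)(C)O[Si](CC)(CC)CC)c(O[Si](C(C)C)(C(C)C)C(C)C)ccc1-c1cc2c(OC)cc(OCc3ccccc3)cc2oc1=O | intermediate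
21 | 7-(benzyloxy)-3-[4-hydroxy-3-(3-hydroxy-3-methylbutyl)-2-methoxyphenyl]-5-methoxy-2H-chromen-2-one | COc1c(CCC(C)(C)O)c(O)ccc1-c1cc2c(OC)cc(OCc3ccccc3)cc2oc1=O | intermediate
22 | 7-(benzyloxy)-5-methoxy-3-(5-methoxy-2,2-dimethyl-3,4-dihydro-2H-chromen-6-yl)-2H-chromen-2-one | COc1c(-c2cc3c(OC)cc(OCc4ccccc4)cc3oc2=O)ccc2c1CCC(C)(C)O2 | intermediate
23 | 7-hydroxy-5-methoxy-3-(5-methoxy-2,2-dimethyl-3,4-dihydro-2H-chromen-6-yl)-2H-chromen-2-one (CNP0139207.0) | COc1c(-c2cc3c(OC)cc(O)cc3oc2=O)ccc2c1CCC(C)(C)O2 | target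

**Step count**

Total: 12 steps. Longest linear sequence: 9 steps (7 → 23, steps 4–12); the alkyne branch (steps 1–3) joins at step 8.

**Steps most likely to fail**

1. Step 8. The absorbed light may be spent on E/Z isomerization or on [2+2] photodimerization at the coumarin C3=C4 bond instead of N2 loss, and the phenol formed may be acylated by unreacted ketene. The fallback generates the same vinylketene thermally in the dark and sets out from 14. Wolff rearrangement with PhCO2Ag (cat.) and Et3N in THF–H2O with water capture (Arndt–Eistert homologation) should give (3E)-4-[7-(benzyloxy)-5-methoxy-2-oxo-2H-chromen-3-yl]but-3-enoic acid F1. Oxalyl chloride with catalytic DMF converts it into (3E)-4-[7-(benzyloxy)-5-methoxy-2-oxo-2H-chromen-3-yl]but-3-enoyl chloride F2. Slow addition of Et3N to F2 and 6 in toluene at 20 °C, then heating to 80–110 °C, dehydrochlorinates F2 to vinylketene 15, which enters the same [2+2]/4π/6π cascade through 16, 17 and 18. The fallback returns to the route at 19.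

2. Step 7. 1,3-Dipolar cycloaddition of diazomethane to the electron-poor dienoyl π-system (pyrazoline formation) may compete with C-acylation. The fallback sets out from acid chloride 13 and avoids diazomethane. Negishi acylation with MeZnCl and Pd(PPh3)4 (cat.) in THF at 0 °C should give 7-(benzyloxy)-5-methoxy-3-[(1E)-3-oxobut-1-en-1-yl]-2H-chromen-2-one F3. Kinetic enolization with LiN(SiMe3)2 at −78 °C and trifluoroacetylation with CF3CO2CH2CF3 gives 7-(benzyloxy)-5-methoxy-3-[(1E)-6,6,6-trifluoro-3,5-dioxohex-1-en-1-yl]-2H-chromen-2-one F4, which is not isolated. Detrifluoroacetylative diazo transfer with MsN3, Et3N and H2O in MeCN at 20 °C returns to the route at 14.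

3. Step 5. Condensation of the hindered, electron-rich, hydrogen-bonded aldehyde may be slow while the glutaconate self-condenses under the amine base. The fallback sets out from 8 and builds the coumarin first. Wittig olefination with Ph3P=CHCO2Et in PhNEt2 at reflux, with thermal alkene isomerization and lactonization, should give 7-(benzyloxy)-5-methoxy-2H-chromen-2-one F5. A C3-selective dehydrogenative Heck (Fujiwara–Moritani) coupling with ethyl acrylate, using Pd(OAc)2 (cat.), AgOAc and PivOH at 100 °C, proceeds by palladation of the nucleophilic coumarin C3–H by divalent palladium. The fallback returns to the route at 10.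

**Further compounds**

F1 | step 8 | (3E)-4-[7-(benzyloxy)-5-methoxy-2-oxo-2H-chromen-3-yl]but-3-enoic acid | OC(=O)C/C=C/c1cc2c(OC)cc(OCc3ccccc3)cc2oc1=O
F2 | step 8 | (3E)-4-[7-(benzyloxy)-5-methoxy-2-oxo-2H-chromen-3-yl]but-3-enoyl chloride | ClC(=O)C/C=C/c1cc2c(OC)cc(OCc3ccccc3)cc2oc1=O
F3 | step 7 | 7-(benzyloxy)-5-methoxy-3-[(1E)-3-oxobut-1-en-1-yl]-2H-chromen-2-one | CC(=O)/C=C/c1cc2c(OC)cc(OCc3ccccc3)cc2oc1=O
F4 | step 7 | 7-(benzyloxy)-5-methoxy-3-[(1E)-6,6,6-trifluoro-3,5-dioxohex-1-en-1-yl]-2H-chromen-2-one | O=C(CC(=O)C(F)(F)F)/C=C/c1cc2c(OC)cc(OCc3ccccc3)cc2oc1=O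
F5 | step 5 | 7-(benzyloxy)-5-methoxy-2H-chromen-2-one | COc1cc(OCc2ccccc2)cc2oc(=O)ccc12
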